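All runs were computed with made-up constants; scatter was added.

**One flask.** With a small charge of substrate I want to run one flask, not four, so I must choose how much third reagent goes in. I count it as a multiple of the substrate charge.

in all of them: substrate 0.010 M

|  | partner | second reagent | third reagent | remark | time |
|---|---|---|---|---|---|
| cedar | 0.012 M | 0.011 M | 0.0072 M | run made earlier |  |
| alder | 0.012 M | 0.011 M | 0.045 M | run made earlier |  |
| theta | 0.0120 M | 0.0110 M | 0.00600 M |  | 80 min |
| epsilon | 0.0120 M | 0.0110 M | 0.0120 M |  | 80 min |
| alpha | 0.0120 M | 0.0110 M | 0.0200 M |  | 80 min |
| eta | 0.0120 M | 0.0110 M | 0.0400 M |  | 80 min |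

- cedar (time / min: target / %, substrate / %): 6.00: 0, 86; 15.0: 6, 67; 30.0: 9, 47; 80.0: 24, 19
- alder (time / min: target / %, substrate / %): 6.00: 0, 78; 15.0: 9, 64; 30.0: 18, 49; 80.0: 16, 23

(each reading ± 2 percentage points)

- the analysis behind the earlier runs scatters by 2 percentage points, standard deviation
- "hardly changes" means that all values lie within two and a half points (for a concentration: within two and a half percent of the largest)
- a step back or a flat step of under half a point counts as no turn

1. amount of target at the end, in percent of the substrate charged for theta, epsilon, alpha, eta, in this order
2. how the row runs (falls all the way / rises, then falls / hardly changes / rises all the way / falls, then rises)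

**Reading the runs.** Substrate reads 19 % in cedar and 23 % in alder at 80.0 min, close for a scatter of 2 percentage points, so I take the loss of substrate as much the same in both runs. At 30.0 min, alder reads twice the target of cedar, yet at 80.0 min it reads less than cedar (16 % against 24 %). I therefore assume that third reagent speeds both the making and the loss of target, so that its multiple and the time count together as a product.

**My reckoning.** Alder's highest reading comes at 30.0 min, though this is a coarse reading, with 18 % against 16 % later. Its multiple is 4.50. Spreading the same product over 80 min gives a first answer of 1.69. But alder's target reads 0 % at 6.00 min, so I go round once more and count minutes past that lag. Alder's multiple times its minutes past the lag gives 108 min; I use this product, the reach, to estimate when target tops for a given multiple. Divided by the 74.0 min that the asked time leaves past the lag, it gives an estimated best multiple of 1.46. Cedar's multiple of 0.720 puts its estimated top at 156 min, and cedar's target reads higher at 80.0 min than at 30.0 min.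

**The decision.** Epsilon, at 1.20, lies nearer my best multiple than alpha, at 2.00, and it takes a smaller charge of third reagent than alpha, so I charge epsilon.

**The forecast.** It gives 19 %, 26 %, 27 % and 19 %, so it rises, then falls, and its grounds read: “The maximum lies near 0.015 M, so the row rises, then falls.” Its row stands higher at alpha than at epsilon, where my choice is epsilon.

**The result.** The flasks give 24.1 %, 31.2 %, 29.2 % and 16.0 %, so the row rises, then falls.

    third reagent + intermediate B → target (k = 0.0450 M⁻¹ s⁻¹)
    second reagent + intermediate A → intermediate B (k = 0.260 M⁻¹ s⁻¹)
    substrate + partner → intermediate A (k = 0.0440 M⁻¹ s⁻¹)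
    third reagent + target → over-reaction product (k = 0.0210 M⁻¹ s⁻¹)

**Reach again.** The row turns at a multiple of 1.38, beside my 1.46. For epsilon the reach puts the top at 96.0 min, later than the end, and epsilon's target goes from 17.9 % at 40.0 min to 31.2 % at 80.0 min. For eta it puts the top at 33.0 min, earlier than the end, and eta's target goes from 19.9 % at 40.0 min to 16.0 % at 80.0 min.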